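**Plan**
- Retrosynthesis, last cut first: the 4-bromo-3,3-dimethylcyclohexanol ring is opened at the bond between its CMe2 carbon and the ring CH2 next to the carbinol, together with its C–Br and C–OH bonds. In that ring Br sits on the carbon next to CMe2 and the carbinol carbon lies two bonds from CMe2 through a CH2, which is the trace of Br+ on a prenyl end trapped by an exo-methylene alkene and then by water (diene 20).
- Next cuts: the exo-methylene and homoprenyl chain (Wittig, Weinreb ketone synthesis), bond C2–C3 of the hydrindane cyclopentane (5-exo radical conjugate addition), the carbinol methyl (organocerium), and bond C3a–C7a with its C–Br (bromonium cyclisation of a vicinal bromochloride ended by a β-keto ester).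
- Forward: C6 chain by carboalumination, enantioselective bromochlorination, acetoacetate alkylation, bromocyclohexanone (ring 1), cyclopentane (ring 2, trans-hydrindane), side chain, bromocyclohexanol (ring 3).
- Stereochemistry: absolute configuration from the catalytic bromochlorination (C7, C7a); the chair cyclisation sets C3a; equatorial methyl delivery sets C4; allylic strain in the radical closure sets C3; the enzyme sets the ring-A C–Br and axial water capture sets the ring-A carbinol.

Key step: step 13

Remark: in step 2 the antipode of the chiral Schiff-base ligand is taken to be the one that gives (2S,3R)-5. TBS = tert-butyl(dimethyl)silyl.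

Step 1
Reactants: 1 tert-butyl(but-3-yn-1-yloxy)dimethylsilane
Product: 4 (2E)-5-(TBSO)-3-methylpent-2-en-1-ol, via alkenylalane 2 (not isolated), via lithium alkenylalanate 3 (not isolated)
Conditions: Me3Al, Cp2ZrCl2 (cat.), CH2Cl2, 0 °C to rt; n-BuLi, THF, −78 °C; (CH2O)n, rt
Reagents that add atoms: trimethylaluminium C[Al](C)C; formaldehyde (as paraformaldehyde) C=O
Why: Negishi carboalumination: Zr-catalysed syn addition of Me–Al puts methyl on the internal and aluminium on the terminal alkyne carbon, and hydroxymethylation of the alanate with retention gives the (E)-trisubstituted allylic alcohol.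

Step 2
Reactants: 4 (2E)-5-(TBSO)-3-methylpent-2-en-1-ol
Product: 5 (2S,3R)-2-bromo-5-(TBSO)-3-chloro-3-methylpentan-1-ol
Conditions: NBS, ClTi(OiPr)3, chiral tridentate Schiff-base ligand (cat.), hexanes, −20 °C
Reagents that add atoms: N-bromosuccinimide O=C1CCC(=O)N1Br; chlorotitanium triisopropoxide CC(C)O[Ti](Cl)(OC(C)C)OC(C)C
Why: Titanium-mediated catalytic enantioselective bromochlorination of an allylic alcohol: the ligand-bound titanium alkoxide directs anti addition with bromine on C2 and chloride on the tertiary C3 (Markovnikov), so the future ring carbons C7 and C7a are both set here from the (E)-alkene and the ligand.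

Step 3
Reactants: 5 (2S,3R)-2-bromo-5-(TBSO)-3-chloro-3-methylpentan-1-ol; 6 methyl acetoacetate
Product: 8 methyl (6S,7R)-6-bromo-9-(TBSO)-7-chloro-7-methyl-3-oxononanoate, via primary triflate 7 (not isolated)
Conditions: Tf2O, 2,6-lutidine, CH2Cl2, −78 °C; transfer into the dianion of 6 (NaH, then n-BuLi, THF, 0 °C), −78 °C
Reagents that add atoms: none
Why: Triflation of the primary alcohol and SN2 γ-alkylation with the acetoacetate dianion at low temperature, where displacement of the primary triflate should outrun elimination and the hindered secondary bromide and tertiary chloride stay untouched.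

Step 4
Reactants: 8 methyl (6S,7R)-6-bromo-9-(TBSO)-7-chloro-7-methyl-3-oxononanoate
Product: 9 methyl (1S,2S,3S)-3-bromo-2-[2-(TBSO)ethyl]-2-methyl-6-oxocyclohexane-1-carboxylate
Conditions: (CF3)2CHOH (HFIP), NaHCO3, 25 °C
Reagents that add atoms: none
Why: Enantiospecific solvolytic bromonium polyene cyclisation: in HFIP the tertiary chloride ionises with participation of the vicinal bromine and the H-bonded enol of the β-keto ester attacks the tertiary carbon anti to bromine through a chair (6-endo-trig), which gives equatorial Br, axial methyl and equatorial ester, while HFIP solvation of the enol oxygen favours C- over O-alkylation.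

Step 5
Reactants: 9 methyl (1S,2S,3S)-3-bromo-2-[2-(TBSO)ethyl]-2-methyl-6-oxocyclohexane-1-carboxylate
Product: 10 methyl (1S,2S,3S,6R)-3-bromo-2-[2-(TBSO)ethyl]-6-hydroxy-2,6-dimethylcyclohexane-1-carboxylate
Conditions: MeMgBr, anhydrous CeCl3, THF, −78 °C
Reagents that add atoms: methylmagnesium bromide C[Mg]Br
Why: Organocerium 1,2-addition, which suppresses enolisation of the β-keto ester; the axial face of the ketone is blocked by the syn-axial ring methyl, so methyl enters equatorially and the new tertiary OH is axial, cis to that methyl.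

Step 6
Reactants: 10 methyl (1S,2S,3S,6R)-3-bromo-2-[2-(TBSO)ethyl]-6-hydroxy-2,6-dimethylcyclohexane-1-carboxylate
Product: 11 (1R,2R,3S,4S)-4-bromo-3-[2-(TBSO)ethyl]-2-(hydroxymethyl)-1,3-dimethylcyclohexan-1-ol
Conditions: DIBAL-H (excess), CH2Cl2, −78 to 0 °C; Rochelle salt work-up
Reagents that add atoms: none
Why: DIBAL-H reduction of the methyl ester to the primary alcohol; the secondary bromide, the silyl ether and the tertiary alcohol are inert.

Step 7
Reactants: 11 (1R,2R,3S,4S)-4-bromo-3-[2-(TBSO)ethyl]-2-(hydroxymethyl)-1,3-dimethylcyclohexan-1-ol; 12 N-methoxy-N-methyl-2-(triphenylphosphoranylidene)acetamide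
Product: 14 (2E)-3-{(1S,2S,3S,6R)-3-bromo-2-[2-(TBSO)ethyl]-6-hydroxy-2,6-dimethylcyclohexyl}-N-methoxy-N-methylprop-2-enamide, via hydroxy aldehyde 13 (not isolated)
Conditions: Dess–Martin periodinane, NaHCO3, CH2Cl2, 0 °C; then 12, 40 °C
Reagents that add atoms: none
Why: Dess–Martin oxidation of the primary alcohol followed in the same flask by Wittig olefination with the stabilised ylide under neutral conditions, which spares the β-hydroxy aldehyde from retro-aldol cleavage, dehydration and epimerisation and gives the (E)-enamide.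

Step 8
Reactants: 14 (2E)-3-{(1S,2S,3S,6R)-3-bromo-2-[2-(TBSO)ethyl]-6-hydroxy-2,6-dimethylcyclohexyl}-N-methoxy-N-methylprop-2-enamide
Product: 15 (2E)-3-[(1S,2S,3S,6R)-3-bromo-6-hydroxy-2-(2-hydroxyethyl)-2,6-dimethylcyclohexyl]-N-methoxy-N-methylprop-2-enamide
Conditions: HF·pyridine, pyridine/THF, 0 °C
Reagents that add atoms: none
Why: Fluoride desilylation under buffered acidic conditions, chosen over TBAF so that no alkoxide forms that could add to the enamide (oxa-Michael).

Step 9
Reactants: 15 (2E)-3-[(1S,2S,3S,6R)-3-bromo-6-hydroxy-2-(2-hydroxyethyl)-2,6-dimethylcyclohexyl]-N-methoxy-N-methylprop-2-enamide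
Product: 16 (2E)-3-[(1S,2S,3S,6R)-3-bromo-6-hydroxy-2-(2-iodoethyl)-2,6-dimethylcyclohexyl]-N-methoxy-N-methylprop-2-enamide
Conditions: I2, PPh3, imidazole, CH2Cl2, 0 °C
Reagents that add atoms: iodine II
Why: Appel-type iodination (PPh3/I2/imidazole) converts only the primary alcohol, since the hindered tertiary alcohol does not form the oxyphosphonium salt.

Step 10
Reactants: 16 (2E)-3-[(1S,2S,3S,6R)-3-bromo-6-hydroxy-2-(2-iodoethyl)-2,6-dimethylcyclohexyl]-N-methoxy-N-methylprop-2-enamide
Product: 17 2-[(1S,3aS,4S,7R,7aS)-4-bromo-7-hydroxy-3a,7-dimethyloctahydro-1H-inden-1-yl]-N-methoxy-N-methylacetamide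
Conditions: (Me3Si)3SiH (slight excess, slow addition), AIBN, benzene (high dilution), 80 °C
Reagents that add atoms: none
Why: Giese-type 5-exo-trig radical cyclisation: the silyl radical abstracts iodine far faster than the hindered secondary bromine, the primary radical adds to the β-carbon of the enamide in the conformer whose allylic C–H eclipses the alkene (A1,3 strain), so the CH2C(O)N arm ends trans to the carbinol carbon (1S in 17), and the trans ring fusion is already fixed by the two equatorial arms.

Step 11
Reactants: 17 2-[(1S,3aS,4S,7R,7aS)-4-bromo-7-hydroxy-3a,7-dimethyloctahydro-1H-inden-1-yl]-N-methoxy-N-methylacetamide; 18 5-bromo-2-methylpent-2-ene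
Product: 19 1-[(1S,3aS,4S,7R,7aS)-4-bromo-7-hydroxy-3a,7-dimethyloctahydro-1H-inden-1-yl]-6-methylhept-5-en-2-one
Conditions: 18, Mg, THF (Grignard formation); then 17, THF, 0 °C; aq. NH4Cl
Reagents that add atoms: none
Why: Weinreb ketone synthesis: the chelated tetrahedral intermediate stops the Grignard addition at the ketone, one further equivalent only deprotonates the tertiary alcohol, and the equatorial secondary bromide is inert.

Step 12
Reactants: 19 1-[(1S,3aS,4S,7R,7aS)-4-bromo-7-hydroxy-3a,7-dimethyloctahydro-1H-inden-1-yl]-6-methylhept-5-en-2-one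
Product: 20 (3S,3aS,4R,7S,7aS)-7-bromo-4,7a-dimethyl-3-(6-methyl-2-methylidenehept-5-en-1-yl)octahydro-1H-inden-4-ol
Conditions: Ph3PCH3Br, KOtBu, THF, 0 °C to rt
Reagents that add atoms: methyltriphenylphosphonium bromide C[P+](c1ccccc1)(c1ccccc1)c1ccccc1.[Br-]
Why: Wittig methylenation of the unhindered dialkyl ketone; the equatorial bromide has no anti-periplanar hydrogen, so E2 elimination by the ylide should not compete.

Step 13
Reactants: 20 (3S,3aS,4R,7S,7aS)-7-bromo-4,7a-dimethyl-3-(6-methyl-2-methylidenehept-5-en-1-yl)octahydro-1H-inden-4-ol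
Product: 21 (3S,3aS,4R,7S,7aS)-7-bromo-3-{[(1S,4S)-4-bromo-1-hydroxy-3,3-dimethylcyclohexyl]methyl}-4,7a-dimethyloctahydro-1H-inden-4-ol
Conditions: vanadium-dependent bromoperoxidase (panel hit that gives the 4S centre of ring A), KBr, H2O2 (slow addition), Na3VO4 (trace), MES buffer pH 6.5/EtOH, 25 °C
Reagents that add atoms: potassium bromide [K+].[Br-]; water O
Why: Proposed new method: a vanadium-dependent bromoperoxidase oxidises bromide with H2O2 to an enzyme-bound Br+ equivalent that is delivered to the electron-richer trisubstituted (prenyl) alkene, the bromonium ion is opened at its CMe2 carbon by the CH2 terminus of the 1,1-disubstituted alkene (cation–olefin cyclisation), and water captures the resulting tertiary cyclohexyl cation. The closest known reaction type is the bromoperoxidase-catalysed bromonium cyclisation of acyclic terpenols (nerolidol to the snyderols), extended here to an exo-methylene terminator with water termination on a substrate that already carries stereocentres. The ring closes in the 6-endo-trig mode through a chair in which bromine is anti to the forming C–C bond and therefore equatorial. The C–Br centre (4S of ring A) has no stereocentre nearby and is controlled by the enzyme, which must deliver bromine to one face of the prenyl alkene; the carbinol centre (1S) is controlled by the ring, water entering axially so that the bulky CH2-hydrindanyl group stays equatorial and avoids the syn-axial methyl, which places OH cis to Br. The step needs selectivity for the prenyl over the methylene alkene, for cyclisation over bromohydrin formation, and for water over the hydrindane hydroxyl as terminating nucleophile: alkene substitution secures the first, and internal ether formation is disfavoured because it would need a tetrahydropyran trans-fused to the already trans-fused cyclopentane.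

**Compound list**
1 | tert-butyl(but-3-yn-1-yloxy)dimethylsilane | C#CCCO[Si](C)(C)C(C)(C)C | starting material
2 | [(1E)-4-{[tert-butyl(dimethyl)silyl]oxy}-2-methylbut-1-en-1-yl]dimethylalumane | C[Al](C)/C=C(\C)CCO[Si](C)(C)C(C)(C)C | intermediate
3 | lithium butyl[(1E)-4-{[tert-butyl(dimethyl)silyl]oxy}-2-methylbut-1-en-1-yl]dimethylaluminate | [Li+].CCCC[Al-](C)(C)/C=C(\C)CCO[Si](C)(C)C(C)(C)C | intermediate
4 | (2E)-5-{[tert-butyl(dimethyl)silyl]oxy}-3-methylpent-2-en-1-ol | OC/C=C(\C)CCO[Si](C)(C)C(C)(C)C | intermediate
5 | (2S,3R)-2-bromo-5-{[tert-butyl(dimethyl)silyl]oxy}-3-chloro-3-methylpentan-1-ol | OC[C@H](Br)[C@](C)(Cl)CCO[Si](C)(C)C(C)(C)C | intermediate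
6 | methyl acetoacetate (methyl 3-oxobutanoate) | COC(=O)CC(C)=O | starting material
7 | (2S,3R)-2-bromo-5-{[tert-butyl(dimethyl)silyl]oxy}-3-chloro-3-methylpentyl trifluoromethanesulfonate | FC(F)(F)S(=O)(=O)OC[C@H](Br)[C@](C)(Cl)CCO[Si](C)(C)C(C)(C)C | intermediate
8 | methyl (6S,7R)-6-bromo-9-{[tert-butyl(dimethyl)silyl]oxy}-7-chloro-7-methyl-3-oxononanoate | COC(=O)CC(=O)CC[C@H](Br)[C@](C)(Cl)CCO[Si](C)(C)C(C)(C)C | intermediate
9 | methyl (1S,2S,3S)-3-bromo-2-(2-{[tert-butyl(dimethyl)silyl]oxy}ethyl)-2-methyl-6-oxocyclohexane-1-carboxylate (Br equatorial, ring methyl axial, ester equatorial) | COC(=O)[C@@H]1C(=O)CC[C@H](Br)[C@@]1(C)CCO[Si](C)(C)C(C)(C)C | intermediate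
10 | methyl (1S,2S,3S,6R)-3-bromo-2-(2-{[tert-butyl(dimethyl)silyl]oxy}ethyl)-6-hydroxy-2,6-dimethylcyclohexane-1-carboxylate (OH axial, cis to the C2 methyl) | COC(=O)[C@@H]1[C@](C)(O)CC[C@H](Br)[C@@]1(C)CCO[Si](C)(C)C(C)(C)C | intermediate
11 | (1R,2R,3S,4S)-4-bromo-3-(2-{[tert-butyl(dimethyl)silyl]oxy}ethyl)-2-(hydroxymethyl)-1,3-dimethylcyclohexan-1-ol | OC[C@@H]1[C@](C)(O)CC[C@H](Br)[C@@]1(C)CCO[Si](C)(C)C(C)(C)C | intermediate
12 | N-methoxy-N-methyl-2-(triphenylphosphoranylidene)acetamide | CON(C)C(=O)C=P(c1ccccc1)(c1ccccc1)c1ccccc1 | starting material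
13 | (1S,2S,3S,6R)-3-bromo-2-(2-{[tert-butyl(dimethyl)silyl]oxy}ethyl)-6-hydroxy-2,6-dimethylcyclohexane-1-carbaldehyde | O=C[C@@H]1[C@](C)(O)CC[C@H](Br)[C@@]1(C)CCO[Si](C)(C)C(C)(C)C | intermediate
14 | (2E)-3-[(1S,2S,3S,6R)-3-bromo-2-(2-{[tert-butyl(dimethyl)silyl]oxy}ethyl)-6-hydroxy-2,6-dimethylcyclohexyl]-N-methoxy-N-methylprop-2-enamide | CON(C)C(=O)/C=C/[C@@H]1[C@](C)(O)CC[C@H](Br)[C@@]1(C)CCO[Si](C)(C)C(C)(C)C | intermediate
15 | (2E)-3-[(1S,2S,3S,6R)-3-bromo-6-hydroxy-2-(2-hydroxyethyl)-2,6-dimethylcyclohexyl]-N-methoxy-N-methylprop-2-enamide | CON(C)C(=O)/C=C/[C@@H]1[C@](C)(O)CC[C@H](Br)[C@@]1(C)CCO | intermediate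
16 | (2E)-3-[(1S,2S,3S,6R)-3-bromo-6-hydroxy-2-(2-iodoethyl)-2,6-dimethylcyclohexyl]-N-methoxy-N-methylprop-2-enamide | CON(C)C(=O)/C=C/[C@@H]1[C@](C)(O)CC[C@H](Br)[C@@]1(C)CCI | intermediate
17 | 2-[(1S,3aS,4S,7R,7aS)-4-bromo-7-hydroxy-3a,7-dimethyloctahydro-1H-inden-1-yl]-N-methoxy-N-methylacetamide (trans-fused) | CON(C)C(=O)C[C@@H]1CC[C@]2(C)[C@@H](Br)CC[C@@](C)(O)[C@@H]12 | intermediate
18 | 5-bromo-2-methylpent-2-ene | CC(C)=CCCBr | starting material
19 | 1-[(1S,3aS,4S,7R,7aS)-4-bromo-7-hydroxy-3a,7-dimethyloctahydro-1H-inden-1-yl]-6-methylhept-5-en-2-one | CC(C)=CCCC(=O)C[C@@H]1CC[C@]2(C)[C@@H](Br)CC[C@@](C)(O)[C@@H]12 | intermediate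
20 | (3S,3aS,4R,7S,7aS)-7-bromo-4,7a-dimethyl-3-(6-methyl-2-methylidenehept-5-en-1-yl)octahydro-1H-inden-4-ol | CC(C)=CCCC(=C)C[C@@H]1CC[C@]2(C)[C@@H](Br)CC[C@@](C)(O)[C@@H]12 | intermediate
21 | (3S,3aS,4R,7S,7aS)-7-bromo-3-{[(1S,4S)-4-bromo-1-hydroxy-3,3-dimethylcyclohexyl]methyl}-4,7a-dimethyloctahydro-1H-inden-4-ol | CC1(C)C[C@@](O)(C[C@@H]2CC[C@]3(C)[C@@H](Br)CC[C@@](C)(O)[C@@H]23)CC[C@@H]1Br | target

Total step count: 13. Longest linear sequence: 13 steps (from 1; compounds 6, 12 and 18 are purchased).

**Steps most likely to fail**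

1. Step 13 (bears the label). What may go wrong: the enzyme may deliver bromine to both faces of the remote prenyl alkene. The cation may also be quenched from the equatorial face, by proton loss, or by the hydrindane hydroxyl. Water may open the bromonium ion before cyclisation, and the lipophilic substrate may stay out of the aqueous phase. The fallback uses known chemistry, sets out from 20 and returns at 21 in two operations. A mercury(II)-induced cation–olefin cyclisation with water termination (Hg(OTf)2·PhNMe2, MeCN/H2O, −20 °C; then aqueous NaCl) should give the organomercuric chloride F1 with the C–Hg bond equatorial. Brominative demercuration (Br2, LiBr, pyridine, O2, 0 °C) then replaces mercury by bromine. Face selectivity at the prenyl group is given up in this way, so 21 should arise together with ring-A diastereomers and would be separated by preparative HPLC.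

2. Step 3. What may go wrong: E2 loss of triflate or of HCl, halophilic attack by the strongly basic dianion, or 1,2-migration of bromine in the β-bromo triflate before alkylation. The fallback sets out from 4 and returns at 9, and completes the carbon chain before any halogen is introduced. Appel bromination of 4 (CBr4, PPh3, CH2Cl2) gives the allylic bromide F2, which alkylates the acetoacetate dianion to the achiral keto ester F3. A catalytic enantioselective bromonium polyene cyclisation of F3 (chiral BINOL-derived thiophosphoramide or phosphoramidite Lewis base, DBDMH or NBS, toluene, −40 °C) should then give 9 directly, so that steps 2 to 4 are replaced.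

3. Step 4. What may go wrong: attack through the enol oxygen instead of carbon, proton loss from the cation to an allylic bromide, or erosion of stereospecificity by bromonium transfer between molecules. The fallback sets out from 8 and returns at 9, and accepts O-cyclisation. The solvolysis is run to the cyclic vinylogous carbonate F4. SnCl4 (CH2Cl2, −78 to 0 °C) then ionises its tertiary C–O bond again, with bromine participation, so that the thermodynamically preferred C-cyclised keto ester 9 should form.

Further compounds
F1 | step 13 | chlorido{(1S,4S)-4-{[(1S,3aS,4S,7R,7aS)-4-bromo-7-hydroxy-3a,7-dimethyloctahydro-1H-inden-1-yl]methyl}-4-hydroxy-2,2-dimethylcyclohexyl}mercury | CC1(C)C[C@@](O)(C[C@@H]2CC[C@]3(C)[C@@H](Br)CC[C@@](C)(O)[C@@H]23)CC[C@@H]1[Hg]Cl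
F2 | step 3 | {[(3E)-5-bromo-3-methylpent-3-en-1-yl]oxy}(tert-butyl)dimethylsilane | BrC/C=C(\C)CCO[Si](C)(C)C(C)(C)C
F3 | step 3 | methyl (6E)-9-{[tert-butyl(dimethyl)silyl]oxy}-7-methyl-3-oxonon-6-enoate | COC(=O)CC(=O)CC/C=C(\C)CCO[Si](C)(C)C(C)(C)C
F4 | step 4 | methyl (2Z)-2-[(5S,6R)-5-bromo-6-(2-{[tert-butyl(dimethyl)silyl]oxy}ethyl)-6-methyloxan-2-ylidene]acetate | COC(=O)/C=C1/CC[C@H](Br)[C@@](C)(CCO[Si](C)(C)C(C)(C)C)O1
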